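**Retrosynthetic overview**

1. Lactone and side chain (last ring): C12–C13 by an Evans syn-aldol between a C12 aldehyde on the decalin and an (S)-3,4-dihydroxybutanoyl imide (acetonide), then acid-induced lactonisation through O15; C8=C17 by methylenation of a C8 ketone; C9–C11 by Mukaiyama aldol, elimination and hydrogenation.
2. Decalin: rings A and B are closed in one step by an intramolecular Diels–Alder reaction that makes C5–C10 and C6–C7 from an open-chain triene; ring B is the cycloaddition ring, ring A the ring spanned by the tether C1–C4.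
3. Enabling feature: in ring B the exocyclic-methylene carbon C8 is a latent ketone, so C7=C8(OSiEt3)–C9=C10 is a 2-silyloxydiene available from a methyl enone; C6 and C7 are plain CH2 groups, so C6 can carry a nitro group that activates C5=C6 and is later lost by elimination and hydrogenation; C19 is held at the aldehyde level during ring closure to steer the chair of ring A.
4. Open chain: C3–C4 with both stereocentres by iridium-catalysed tert-(hydroxy)prenylation with isoprene oxide; the C10=C9–C8(=O)–C7 enone by alkyne carboalumination and acylation; the nitroalkene by nitration of the C5=C6 vinyl group.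
5. Order of ring formation: rings A and B together (step 7), then the γ-lactone (step 16).

Key step: step 7

Assumption: the (S)-Tol-BINAP-modified iridium catalyst is taken to give the (2R,3R) anti diol in step 1; if the sense of induction proves opposite, the (R)-ligand is used with no other change.

Step 1
Reactants: 1 5-(trimethylsilyl)pent-4-yn-1-ol; 2 2-methyl-2-vinyloxirane (isoprene oxide, racemic, in excess)
Product: 4 (2R,3R)-2-ethenyl-2-methyl-7-(trimethylsilyl)hept-6-yne-1,3-diol, via 5-(trimethylsilyl)pent-4-ynal 3 (not isolated)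
Conditions: π-allyliridium C,O-benzoate complex prepared from [Ir(cod)Cl]2, (S)-Tol-BINAP, 4-cyano-3-nitrobenzoic acid and allyl acetate (5 mol%), K3PO4 (5 mol%), THF, 60 °C
Reagents that add atoms: none
Why: Iridium-catalysed transfer-hydrogenative carbonyl tert-(hydroxy)prenylation, in which the catalyst dehydrogenates 1 to aldehyde 3 and opens isoprene oxide to a (hydroxymethyl)(methyl)allyl–iridium species that adds to 3 through a closed chair-like transition state, so that the quaternary C4 and the carbinol C3 are formed anti (C3–OH anti to CH2OH) with the absolute sense fixed by the Tol-BINAP ligand.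

Step 2
Reactants: 4 (2R,3R)-2-ethenyl-2-methyl-7-(trimethylsilyl)hept-6-yne-1,3-diol
Product: 5 (2R,3R)-2-ethenyl-2-methylhept-6-yne-1,3-diol
Conditions: K2CO3, MeOH, rt
Reagents that add atoms: none
Why: Methoxide-mediated protodesilylation of the alkynylsilane cleaves only the sp-carbon–silicon bond and touches no stereocentre.

Step 3
Reactants: 5 (2R,3R)-2-ethenyl-2-methylhept-6-yne-1,3-diol
Product: 6 (3R,4R)-3-methyl-4-(triethylsilyloxy)-3-[(triethylsilyloxy)methyl]oct-1-en-7-yne
Conditions: Et3SiOTf, 2,6-lutidine, CH2Cl2, −78 to 0 °C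
Reagents that add atoms: triethylsilyl trifluoromethanesulfonate, CC[Si](CC)(CC)OS(=O)(=O)C(F)(F)F
Why: Silyl triflate silylation protects both hydroxyl groups, including the hindered neopentyl secondary one, as triethylsilyl ethers that should survive organoaluminium, radical and mildly basic steps and fall off in the final acid step.

Step 4
Reactants: 6 (3R,4R)-3-methyl-4-(triethylsilyloxy)-3-[(triethylsilyloxy)methyl]oct-1-en-7-yne
Product: 8 (3E,7R,8R)-4,8-dimethyl-7-(triethylsilyloxy)-8-[(triethylsilyloxy)methyl]deca-3,9-dien-2-one, via alkenylalane 7 (not isolated)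
Conditions: Me3Al, Cp2ZrCl2 (25 mol%), CH2Cl2, 0 °C to rt; then THF, AcCl, Pd(PPh3)4 (5 mol%), 0 °C to rt
Reagents that add atoms: trimethylaluminium, C[Al](C)C; acetyl chloride, CC(Cl)=O
Why: Negishi carboalumination (zirconium-catalysed syn addition of Me–Al with methyl on the internal carbon) followed by palladium-catalysed acylation of the alkenylalane with retention should give the (E)-β,β-disubstituted methyl enone, the hindered monosubstituted alkene being inert under these conditions.

Step 5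
Reactants: 8 (3E,7R,8R)-4,8-dimethyl-7-(triethylsilyloxy)-8-[(triethylsilyloxy)methyl]deca-3,9-dien-2-one
Product: 9 (3E,7R,8R,9E)-4,8-dimethyl-10-nitro-7-(triethylsilyloxy)-8-[(triethylsilyloxy)methyl]deca-3,9-dien-2-one
Conditions: AgNO2, TEMPO, 4 Å molecular sieves, ClCH2CH2Cl, 70 °C
Reagents that add atoms: silver nitrite, [Ag+].[O-]N=O
Why: Radical nitration of a terminal alkene, in which the nitro radical adds to the terminal carbon and the TEMPO-trapped adduct eliminates to the (E)-nitroalkene, should be chemoselective because the enone double bond is electron-poor and trisubstituted.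

Step 6
Reactants: 9 (3E,7R,8R,9E)-4,8-dimethyl-10-nitro-7-(triethylsilyloxy)-8-[(triethylsilyloxy)methyl]deca-3,9-dien-2-one
Product: 10 (2S,3R,6E)-2,6-dimethyl-2-[(E)-2-nitroethenyl]-8-oxo-3-(triethylsilyloxy)non-6-enal
Conditions: (COCl)2, DMSO, CH2Cl2, −78 to −30 °C; then Et3N, −78 to 0 °C
Reagents that add atoms: none
Why: Swern oxidation of a primary triethylsilyl ether, in which the chlorosulfonium species cleaves the less hindered primary O–Si bond and the alkoxysulfonium ion collapses to the aldehyde while the secondary silyl ether stays, gives an α-quaternary aldehyde that cannot enolise.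

Step 7
Reactants: 10 (2S,3R,6E)-2,6-dimethyl-2-[(E)-2-nitroethenyl]-8-oxo-3-(triethylsilyloxy)non-6-enal
Product: 12 (1S,2R,4aR,8R,8aS)-1,4a-dimethyl-8-nitro-2,6-bis(triethylsilyloxy)-1,2,3,4,4a,7,8,8a-octahydronaphthalene-1-carbaldehyde, via silyloxy diene 11 (not isolated)
Conditions: Et3SiOTf, Et3N, CH2Cl2 (0.01 M), −78 to 0 °C; then toluene, 80–100 °C
Reagents that add atoms: triethylsilyl trifluoromethanesulfonate, CC[Si](CC)(CC)OS(=O)(=O)C(F)(F)F
Why: Soft enolisation of the methyl ketone of 10 at the α′-methyl group gives the cross-conjugated 2-silyloxy-1,3-diene 11, whose thermal, concerted but asynchronous intramolecular Diels–Alder reaction (1,7,9-decatriene type) with the (E)-nitroalkene forms C5–C10 and C6–C7 in one operation. The closest known reaction types are the thermal cyclisation of (E)-1-nitro-1,7,9-decatrienes and the cycloaddition of silyl dienol ethers generated in situ from enones. Ring B closes as the six-membered ring of the [4+2] cycloaddition (suprafacial on both partners) and ring A as the fused six-membered ring spanned by the four-carbon tether C1–C4, which enforces the fused rather than the bridged regiochemistry. The trans ring fusion (C5–H anti to the C10 methyl) is controlled by the transition state with the nitro group endo and the quaternary C4 exo, since C4 with its three substituents cannot lie under the diene. The configuration of the new quaternary C10 relative to C3 and C4 is controlled by the chair-like tether, in which the small planar formyl group (C19) takes the axial position syn to the inside methyl of the diene while the C4 methyl and the C3 silyloxy group are equatorial. The step needs endo and π-facial selectivity and an intramolecular reaction that outruns the polarity-matched bimolecular pathway; the (E)-nitroalkene, the C19 formyl/C3 silyloxy pair and high dilution are meant to secure these.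

Step 8
Reactants: 12 (1S,2R,4aR,8R,8aS)-1,4a-dimethyl-8-nitro-2,6-bis(triethylsilyloxy)-1,2,3,4,4a,7,8,8a-octahydronaphthalene-1-carbaldehyde
Product: 13 [(1R,2R,4aR,8R,8aS)-1,4a-dimethyl-8-nitro-2,6-bis(triethylsilyloxy)-1,2,3,4,4a,7,8,8a-octahydronaphthalen-1-yl]methanol
Conditions: NaBH4, THF/i-PrOH, −20 to 0 °C
Reagents that add atoms: none
Why: Chemoselective borohydride reduction of the hindered aldehyde returns C19 to the alcohol level, the nitro group and the silyl enol ether being inert under cold, weakly protic conditions.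

Step 9
Reactants: 13 [(1R,2R,4aR,8R,8aS)-1,4a-dimethyl-8-nitro-2,6-bis(triethylsilyloxy)-1,2,3,4,4a,7,8,8a-octahydronaphthalen-1-yl]methanol
Product: 14 triethyl{[(1R,2R,4aR,8R,8aS)-1,4a-dimethyl-8-nitro-2,6-bis(triethylsilyloxy)-1,2,3,4,4a,7,8,8a-octahydronaphthalen-1-yl]methoxy}silane
Conditions: Et3SiCl, imidazole, DMAP (cat.), CH2Cl2, 0 °C
Reagents that add atoms: chlorotriethylsilane, CC[Si](Cl)(CC)CC
Why: Standard silylation of the primary neopentyl alcohol under basic conditions leaves the silyl enol ether and the nitro group untouched.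

Step 10
Reactants: 14 triethyl{[(1R,2R,4aR,8R,8aS)-1,4a-dimethyl-8-nitro-2,6-bis(triethylsilyloxy)-1,2,3,4,4a,7,8,8a-octahydronaphthalen-1-yl]methoxy}silane
Product: 17 ethyl (2Z)-2-[(4aS,5R,6R,8aR)-5,8a-dimethyl-2-oxo-6-(triethylsilyloxy)-5-[(triethylsilyloxy)methyl]-4a,5,6,7,8,8a-hexahydronaphthalen-1(2H)-ylidene]acetate, via silyl aldol 15 (not isolated), via enone silyl aldol 16 (not isolated)
Conditions: ethyl glyoxylate, Et3SiOTf (10 mol%), CH2Cl2, −78 °C; then DBU, −78 °C to rt
Reagents that add atoms: ethyl glyoxylate, CCOC(=O)C=O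
Why: Silyl-triflate-catalysed Mukaiyama aldol addition of the regiodefined enol ether carbon C9 to ethyl glyoxylate is followed by DBU-induced E1cB loss of nitrite from the β-nitro ketone and of triethylsilanolate from the β-silyloxy ketone, so the nitro group leaves without trace and the C9/C11 centres of the adduct are erased (the alkylidene geometry is inconsequential).

Step 11
Reactants: 17 ethyl (2Z)-2-[(4aS,5R,6R,8aR)-5,8a-dimethyl-2-oxo-6-(triethylsilyloxy)-5-[(triethylsilyloxy)methyl]-4a,5,6,7,8,8a-hexahydronaphthalen-1(2H)-ylidene]acetate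
Product: 18 ethyl 2-[(1S,4aS,5R,6R,8aR)-5,8a-dimethyl-2-oxo-6-(triethylsilyloxy)-5-[(triethylsilyloxy)methyl]decahydronaphthalen-1-yl]acetate
Conditions: H2 (1 atm), Pd/C, EtOAc, rt
Reagents that add atoms: none
Why: Heterogeneous hydrogenation saturates the C6=C7 and C9=C11 double bonds, and hydrogen should reach C9 from the face opposite the axial C10 methyl group, which sets C9–H anti to that methyl and places the side chain equatorial.

Step 12
Reactants: 18 ethyl 2-[(1S,4aS,5R,6R,8aR)-5,8a-dimethyl-2-oxo-6-(triethylsilyloxy)-5-[(triethylsilyloxy)methyl]decahydronaphthalen-1-yl]acetate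
Product: 19 ethyl 2-[(1R,4aS,5R,6R,8aS)-5,8a-dimethyl-2-methylidene-6-(triethylsilyloxy)-5-[(triethylsilyloxy)methyl]decahydronaphthalen-1-yl]acetate
Conditions: Zn, CH2Br2, TiCl4, THF; then 18, CH2Cl2, 0 °C to rt
Reagents that add atoms: dibromomethane, BrCBr
Why: Lombardo methylenation, a non-basic titanium–zinc methylene transfer, should convert the hindered C8 ketone into the exocyclic alkene without epimerising C9 and without touching the ester.

Step 13
Reactants: 19 ethyl 2-[(1R,4aS,5R,6R,8aS)-5,8a-dimethyl-2-methylidene-6-(triethylsilyloxy)-5-[(triethylsilyloxy)methyl]decahydronaphthalen-1-yl]acetate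
Product: 20 2-[(1R,4aS,5R,6R,8aS)-5,8a-dimethyl-2-methylidene-6-(triethylsilyloxy)-5-[(triethylsilyloxy)methyl]decahydronaphthalen-1-yl]acetaldehyde
Conditions: i-Bu2AlH, CH2Cl2, −78 °C
Reagents that add atoms: none
Why: Partial reduction of the ester by i-Bu2AlH at low temperature stops at the aluminium hemiacetal, which gives the C12 aldehyde on work-up.

Step 14
Reactants: 21 [(4S)-2,2-dimethyl-1,3-dioxolan-4-yl]acetic acid; 22 (4S)-4-benzyl-1,3-oxazolidin-2-one
Product: 24 (4S)-4-benzyl-3-{[(4S)-2,2-dimethyl-1,3-dioxolan-4-yl]acetyl}-1,3-oxazolidin-2-one, via mixed anhydride 23 (not isolated)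
Conditions: t-BuCOCl, Et3N, THF, −20 °C; then LiCl, 22, rt
Reagents that add atoms: none
Why: N-Acylation of the oxazolidinone through the mixed pivalic anhydride (LiCl/Et3N activation) leaves the dioxolane stereocentre untouched.

Step 15
Reactants: 20 2-[(1R,4aS,5R,6R,8aS)-5,8a-dimethyl-2-methylidene-6-(triethylsilyloxy)-5-[(triethylsilyloxy)methyl]decahydronaphthalen-1-yl]acetaldehyde; 24 (4S)-4-benzyl-3-{[(4S)-2,2-dimethyl-1,3-dioxolan-4-yl]acetyl}-1,3-oxazolidin-2-one
Product: 26 (4S)-4-benzyl-3-{(2R,3R)-2-[(4S)-2,2-dimethyl-1,3-dioxolan-4-yl]-3-hydroxy-4-[(1R,4aS,5R,6R,8aS)-5,8a-dimethyl-2-methylidene-6-(triethylsilyloxy)-5-[(triethylsilyloxy)methyl]decahydronaphthalen-1-yl]butanoyl}-1,3-oxazolidin-2-one, via boron enolate 25 (not isolated)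
Conditions: n-Bu2BOTf, i-Pr2NEt, CH2Cl2, −78 to 0 °C; then 20, −78 to 0 °C; then pH 7 buffer, MeOH, H2O2, 0 °C
Reagents that add atoms: none
Why: Evans syn-aldol reaction, in which the (Z)-boron enolate 25 adds to the aldehyde through a Zimmerman–Traxler chair on the enolate face opposite the benzyl group of the (S)-auxiliary, sets C12 (R) and C13 (R), while C14 (S) comes from the chiral pool.

Step 16
Reactants: 26 (4S)-4-benzyl-3-{(2R,3R)-2-[(4S)-2,2-dimethyl-1,3-dioxolan-4-yl]-3-hydroxy-4-[(1R,4aS,5R,6R,8aS)-5,8a-dimethyl-2-methylidene-6-(triethylsilyloxy)-5-[(triethylsilyloxy)methyl]decahydronaphthalen-1-yl]butanoyl}-1,3-oxazolidin-2-one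
Product: 28 (3R,4S)-4-hydroxy-3-{(1R)-1-hydroxy-2-[(1R,4aS,5R,6R,8aS)-6-hydroxy-5-(hydroxymethyl)-5,8a-dimethyl-2-methylidenedecahydronaphthalen-1-yl]ethyl}oxolan-2-one (target), via hydroxy imide 27 (not isolated)
Conditions: AcOH/THF/H2O (3:1:1), 40 °C
Reagents that add atoms: none
Why: Aqueous acetic acid cleaves both triethylsilyl ethers and the acetonide, and the freed primary C15 hydroxyl attacks the activated imide carbonyl (five-membered ring closure) to give the γ-lactone with release of the auxiliary, no stereocentre being touched.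

**Compound list**

1 | 5-(trimethylsilyl)pent-4-yn-1-ol | C[Si](C)(C)C#CCCCO | starting material
2 | 2-methyl-2-vinyloxirane (isoprene oxide, racemic) | C=CC1(C)CO1 | starting material
3 | 5-(trimethylsilyl)pent-4-ynal (formed in the flask) | C[Si](C)(C)C#CCCC=O | intermediate
4 | (2R,3R)-2-ethenyl-2-methyl-7-(trimethylsilyl)hept-6-yne-1,3-diol | C=C[C@](C)(CO)[C@H](O)CCC#C[Si](C)(C)C | intermediate
5 | (2R,3R)-2-ethenyl-2-methylhept-6-yne-1,3-diol | C=C[C@](C)(CO)[C@H](O)CCC#C | intermediate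
6 | (3R,4R)-3-methyl-4-(triethylsilyloxy)-3-[(triethylsilyloxy)methyl]oct-1-en-7-yne | C=C[C@](C)(CO[Si](CC)(CC)CC)[C@H](O[Si](CC)(CC)CC)CCC#C | intermediate
7 | dimethyl[(1E,5R,6R)-2,6-dimethyl-5-(triethylsilyloxy)-6-[(triethylsilyloxy)methyl]octa-1,7-dien-1-yl]alumane (formed in the flask) | C=C[C@](C)(CO[Si](CC)(CC)CC)[C@H](O[Si](CC)(CC)CC)CC/C(C)=C/[Al](C)C | intermediate
8 | (3E,7R,8R)-4,8-dimethyl-7-(triethylsilyloxy)-8-[(triethylsilyloxy)methyl]deca-3,9-dien-2-one | C=C[C@](C)(CO[Si](CC)(CC)CC)[C@H](O[Si](CC)(CC)CC)CC/C(C)=C/C(C)=O | intermediate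
9 | (3E,7R,8R,9E)-4,8-dimethyl-10-nitro-7-(triethylsilyloxy)-8-[(triethylsilyloxy)methyl]deca-3,9-dien-2-one | [O-][N+](=O)/C=C/[C@](C)(CO[Si](CC)(CC)CC)[C@H](O[Si](CC)(CC)CC)CC/C(C)=C/C(C)=O | intermediate
10 | (2S,3R,6E)-2,6-dimethyl-2-[(E)-2-nitroethenyl]-8-oxo-3-(triethylsilyloxy)non-6-enal | [O-][N+](=O)/C=C/[C@](C)(C=O)[C@H](O[Si](CC)(CC)CC)CC/C(C)=C/C(C)=O | intermediate
11 | (2S,3R,6E)-2,6-dimethyl-2-[(E)-2-nitroethenyl]-3,8-bis(triethylsilyloxy)nona-6,8-dienal (formed in the flask) | [O-][N+](=O)/C=C/[C@](C)(C=O)[C@H](O[Si](CC)(CC)CC)CC/C(C)=C/C(=C)O[Si](CC)(CC)CC | intermediate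
12 | (1S,2R,4aR,8R,8aS)-1,4a-dimethyl-8-nitro-2,6-bis(triethylsilyloxy)-1,2,3,4,4a,7,8,8a-octahydronaphthalene-1-carbaldehyde | CC[Si](CC)(CC)OC=1C[C@@H]([N+](=O)[O-])[C@@H]2[C@](C)(C=O)[C@H](O[Si](CC)(CC)CC)CC[C@@]2(C)C=1 | intermediate
13 | [(1R,2R,4aR,8R,8aS)-1,4a-dimethyl-8-nitro-2,6-bis(triethylsilyloxy)-1,2,3,4,4a,7,8,8a-octahydronaphthalen-1-yl]methanol | CC[Si](CC)(CC)OC=1C[C@@H]([N+](=O)[O-])[C@@H]2[C@](C)(CO)[C@H](O[Si](CC)(CC)CC)CC[C@@]2(C)C=1 | intermediate
14 | triethyl{[(1R,2R,4aR,8R,8aS)-1,4a-dimethyl-8-nitro-2,6-bis(triethylsilyloxy)-1,2,3,4,4a,7,8,8a-octahydronaphthalen-1-yl]methoxy}silane | CC[Si](CC)(CC)OC=1C[C@@H]([N+](=O)[O-])[C@@H]2[C@](C)(CO[Si](CC)(CC)CC)[C@H](O[Si](CC)(CC)CC)CC[C@@]2(C)C=1 | intermediate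
15 | ethyl 2-[(4R,4aS,5R,6R,8aR)-5,8a-dimethyl-4-nitro-2-oxo-6-(triethylsilyloxy)-5-[(triethylsilyloxy)methyl]decahydronaphthalen-1-yl]-2-(triethylsilyloxy)acetate (formed in the flask; mixture at the two new centres) | O=C1C[C@@H]([N+](=O)[O-])[C@@H]2[C@](C)(CO[Si](CC)(CC)CC)[C@H](O[Si](CC)(CC)CC)CC[C@@]2(C)C1C(O[Si](CC)(CC)CC)C(=O)OCC | intermediate
16 | ethyl 2-[(4aS,5R,6R,8aR)-5,8a-dimethyl-2-oxo-6-(triethylsilyloxy)-5-[(triethylsilyloxy)methyl]-1,2,4a,5,6,7,8,8a-octahydronaphthalen-1-yl]-2-(triethylsilyloxy)acetate (formed in the flask; mixture at the two side-chain centres) | O=C1C=C[C@@H]2[C@](C)(CO[Si](CC)(CC)CC)[C@H](O[Si](CC)(CC)CC)CC[C@@]2(C)C1C(O[Si](CC)(CC)CC)C(=O)OCC | intermediate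
17 | ethyl (2Z)-2-[(4aS,5R,6R,8aR)-5,8a-dimethyl-2-oxo-6-(triethylsilyloxy)-5-[(triethylsilyloxy)methyl]-4a,5,6,7,8,8a-hexahydronaphthalen-1(2H)-ylidene]acetate | O=C1C=C[C@@H]2[C@](C)(CO[Si](CC)(CC)CC)[C@H](O[Si](CC)(CC)CC)CC[C@@]2(C)/C1=C/C(=O)OCC | intermediate
18 | ethyl 2-[(1S,4aS,5R,6R,8aR)-5,8a-dimethyl-2-oxo-6-(triethylsilyloxy)-5-[(triethylsilyloxy)methyl]decahydronaphthalen-1-yl]acetate | O=C1CC[C@@H]2[C@](C)(CO[Si](CC)(CC)CC)[C@H](O[Si](CC)(CC)CC)CC[C@@]2(C)[C@@H]1CC(=O)OCC | intermediate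
19 | ethyl 2-[(1R,4aS,5R,6R,8aS)-5,8a-dimethyl-2-methylidene-6-(triethylsilyloxy)-5-[(triethylsilyloxy)methyl]decahydronaphthalen-1-yl]acetate | C=C1CC[C@@H]2[C@](C)(CO[Si](CC)(CC)CC)[C@H](O[Si](CC)(CC)CC)CC[C@@]2(C)[C@@H]1CC(=O)OCC | intermediate
20 | 2-[(1R,4aS,5R,6R,8aS)-5,8a-dimethyl-2-methylidene-6-(triethylsilyloxy)-5-[(triethylsilyloxy)methyl]decahydronaphthalen-1-yl]acetaldehyde | C=C1CC[C@@H]2[C@](C)(CO[Si](CC)(CC)CC)[C@H](O[Si](CC)(CC)CC)CC[C@@]2(C)[C@@H]1CC=O | intermediate
21 | [(4S)-2,2-dimethyl-1,3-dioxolan-4-yl]acetic acid | CC1(C)OC[C@H](CC(=O)O)O1 | starting material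
22 | (4S)-4-benzyl-1,3-oxazolidin-2-one | O=C1OC[C@H](Cc2ccccc2)N1 | starting material
23 | [(4S)-2,2-dimethyl-1,3-dioxolan-4-yl]acetic pivalic anhydride (formed in the flask) | CC1(C)OC[C@H](CC(=O)OC(=O)C(C)(C)C)O1 | intermediate
24 | (4S)-4-benzyl-3-{[(4S)-2,2-dimethyl-1,3-dioxolan-4-yl]acetyl}-1,3-oxazolidin-2-one | CC1(C)OC[C@H](CC(=O)N2[C@@H](Cc3ccccc3)COC2=O)O1 | intermediate
25 | (Z)-dibutylboron enolate of 24 (formed in the flask) | CCCCB(CCCC)O/C(N1[C@@H](Cc2ccccc2)COC1=O)=C\[C@H]1COC(C)(C)O1 | intermediate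
26 | (4S)-4-benzyl-3-{(2R,3R)-2-[(4S)-2,2-dimethyl-1,3-dioxolan-4-yl]-3-hydroxy-4-[(1R,4aS,5R,6R,8aS)-5,8a-dimethyl-2-methylidene-6-(triethylsilyloxy)-5-[(triethylsilyloxy)methyl]decahydronaphthalen-1-yl]butanoyl}-1,3-oxazolidin-2-one | C=C1CC[C@@H]2[C@](C)(CO[Si](CC)(CC)CC)[C@H](O[Si](CC)(CC)CC)CC[C@@]2(C)[C@@H]1C[C@@H](O)[C@@H](C(=O)N3[C@@H](Cc4ccccc4)COC3=O)[C@H]5COC(C)(C)O5 | intermediate
27 | (4S)-4-benzyl-3-{(2R,3R)-2-[(1S)-1,2-dihydroxyethyl]-3-hydroxy-4-[(1R,4aS,5R,6R,8aS)-6-hydroxy-5-(hydroxymethyl)-5,8a-dimethyl-2-methylidenedecahydronaphthalen-1-yl]butanoyl}-1,3-oxazolidin-2-one (formed in the flask) | C=C1CC[C@@H]2[C@](C)(CO)[C@H](O)CC[C@@]2(C)[C@@H]1C[C@@H](O)[C@@H](C(=O)N3[C@@H](Cc4ccccc4)COC3=O)[C@H](O)CO | intermediate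
28 | (3R,4S)-4-hydroxy-3-{(1R)-1-hydroxy-2-[(1R,4aS,5R,6R,8aS)-6-hydroxy-5-(hydroxymethyl)-5,8a-dimethyl-2-methylidenedecahydronaphthalen-1-yl]ethyl}oxolan-2-one | C=C1CC[C@@H]2[C@](C)(CO)[C@H](O)CC[C@@]2(C)[C@@H]1C[C@@H](O)[C@H]1C(=O)OC[C@H]1O | target

**Step count and risks**

Total steps: 16. Longest linear sequence: 15 steps (steps 1–13, 15 and 16); step 14 prepares the aldol partner.

Step 7. The intramolecular cycloaddition may be outrun by the polarity-matched bimolecular reaction of the silyloxy diene with the nitroalkene of a second molecule, or by a 1,5-hydrogen shift in the diene, because the inside methyl group at C10 disfavours the s-cis conformer and the tether imposes the electronically mismatched orientation; silyl-triflate-promoted aldol addition to the formyl group is a further drain. The fallback replaces the cycloaddition by a stepwise ionic annulation and bypasses steps 6 to 9. Setting out from 9, conjugate reduction of the nitroalkene with a Hantzsch ester should give the nitroalkane F1. A Nef reaction (NaOMe; then TiCl3, aqueous NH4OAc) should give the aldehyde F2. Pyrrolidine and AcOH should then bring about intramolecular Michael addition of the aldehyde enamine (C5) to the enone (C10), followed by aldol condensation of the methyl ketone (C7) onto the aldehyde (C6), to give the bicyclic enone F3; the reversible Michael step should favour the trans ring fusion. Kinetic deprotonation at C9 (LiN(i-Pr)2, Et3SiCl, THF, −78 °C) should give the silyl dienol ether F4, which enters the Mukaiyama aldol and elimination of step 10 and comes back to the route at 17.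

Step 5. The nitro radical may attack the enone or its allylic positions, or conversion at the vinyl group next to the quaternary C4 may stall. The fallback rebuilds C6 by ionic chemistry. Setting out from 8, Lemieux–Johnson cleavage (OsO4 cat., NaIO4, 2,6-lutidine) of the monosubstituted alkene should give the aldehyde F5. A Henry reaction with nitromethane (KOt-Bu cat.) should give the nitro alcohol F6, whose mesylate F7 (MsCl, Et3N) should eliminate in the flask to the (E)-nitroalkene 9.

Step 10. Carbon–carbon bond formation at C9, which is flanked by the quaternary C10, may be slow, so that protodesilylation of the enol ether or early loss of nitrite takes over and the regiochemistry of enolisation is lost; the silanolate elimination may also stop half-way. The fallback removes the nitro group first by a radical reaction and then uses a lithium enolate. Setting out from 14, n-Bu3SnH and AIBN (toluene, reflux) should remove the secondary nitro group and give the enol ether F8. MeLi should release the regiodefined lithium enolate, which adds to ethyl glyoxylate to give the aldol F9. Mesylation (MsCl, Et3N) should give F10, which eliminates with DBU to the alkylidene keto ester F11. Hydrogenation as in step 11 returns to the route at 18.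

Further compounds
F1 | step 7 | (3E,7R,8R)-4,8-dimethyl-10-nitro-7-(triethylsilyloxy)-8-[(triethylsilyloxy)methyl]dec-3-en-2-one | [O-][N+](=O)CC[C@](C)(CO[Si](CC)(CC)CC)[C@H](O[Si](CC)(CC)CC)CC/C(C)=C/C(C)=O
F2 | step 7 | (3R,4R,7E)-3,7-dimethyl-9-oxo-4-(triethylsilyloxy)-3-[(triethylsilyloxy)methyl]dec-7-enal | O=CC[C@](C)(CO[Si](CC)(CC)CC)[C@H](O[Si](CC)(CC)CC)CC/C(C)=C/C(C)=O
F3 | step 7 | (4aS,5R,6R,8aS)-5,8a-dimethyl-6-(triethylsilyloxy)-5-[(triethylsilyloxy)methyl]-4a,5,6,7,8,8a-hexahydronaphthalen-2(1H)-one | O=C1C=C[C@@H]2[C@](C)(CO[Si](CC)(CC)CC)[C@H](O[Si](CC)(CC)CC)CC[C@@]2(C)C1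
F4 | step 7 | triethylsilyl dienol ether of F3 (cross-conjugated 2-silyloxy diene C6=C7–C8(OSiEt3)=C9) | CC[Si](CC)(CC)OC=1C=C[C@@H]2[C@](C)(CO[Si](CC)(CC)CC)[C@H](O[Si](CC)(CC)CC)CC[C@@]2(C)C=1
F5 | step 5 | (2R,3R,6E)-2,6-dimethyl-8-oxo-3-(triethylsilyloxy)-2-[(triethylsilyloxy)methyl]non-6-enal | O=C[C@](C)(CO[Si](CC)(CC)CC)[C@H](O[Si](CC)(CC)CC)CC/C(C)=C/C(C)=O
F6 | step 5 | (3E,7R,8S)-9-hydroxy-4,8-dimethyl-10-nitro-7-(triethylsilyloxy)-8-[(triethylsilyloxy)methyl]dec-3-en-2-one (mixture at C9) | [O-][N+](=O)CC(O)[C@](C)(CO[Si](CC)(CC)CC)[C@H](O[Si](CC)(CC)CC)CC/C(C)=C/C(C)=O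
F7 | step 5 | methanesulfonate of F6 (formed in the flask) | [O-][N+](=O)CC(OS(C)(=O)=O)[C@](C)(CO[Si](CC)(CC)CC)[C@H](O[Si](CC)(CC)CC)CC/C(C)=C/C(C)=O
F8 | step 10 | triethyl{[(1R,2R,4aR,8aS)-1,4a-dimethyl-2,6-bis(triethylsilyloxy)-1,2,3,4,4a,7,8,8a-octahydronaphthalen-1-yl]methoxy}silane | CC[Si](CC)(CC)OC=1CC[C@@H]2[C@](C)(CO[Si](CC)(CC)CC)[C@H](O[Si](CC)(CC)CC)CC[C@@]2(C)C=1
F9 | step 10 | ethyl 2-hydroxy-2-[(4aS,5R,6R,8aR)-5,8a-dimethyl-2-oxo-6-(triethylsilyloxy)-5-[(triethylsilyloxy)methyl]decahydronaphthalen-1-yl]acetate (mixture at the two new centres) | O=C1CC[C@@H]2[C@](C)(CO[Si](CC)(CC)CC)[C@H](O[Si](CC)(CC)CC)CC[C@@]2(C)C1C(O)C(=O)OCC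
F10 | step 10 | methanesulfonate of F9 | O=C1CC[C@@H]2[C@](C)(CO[Si](CC)(CC)CC)[C@H](O[Si](CC)(CC)CC)CC[C@@]2(C)C1C(OS(C)(=O)=O)C(=O)OCC
F11 | step 10 | ethyl (2Z)-2-[(4aS,5R,6R,8aR)-5,8a-dimethyl-2-oxo-6-(triethylsilyloxy)-5-[(triethylsilyloxy)methyl]octahydronaphthalen-1(2H)-ylidene]acetate | O=C1CC[C@@H]2[C@](C)(CO[Si](CC)(CC)CC)[C@H](O[Si](CC)(CC)CC)CC[C@@]2(C)/C1=C/C(=O)OCC
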